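(The earlier runs and the new flask were generated by integration for substances that don't exist; noise was put on by code.)

The small charge in Sunday's flask is the starting material, 0.63 M against 0.756 M of fresh partner. Yet at the last reading target holds 31.9% of it, so a balance of that charge leaves 68.1% outside target, and the end of the run needs another account.

in all of them: fresh partner 0.756 M; gas 110 mM (held)
- Sunday's: starting material 0.63 M; the very flask that is asked about, followed so far
- Friday's: starting material 1.3 M; run made earlier
- flask: starting material 0.63 M; time 3.0 min

- Sunday's (time / s: target / %): 10.0: 4.7; 15.0: 8.1; 25.0: 16.5; 40.0: 23.3; 60.0: 28.5; 120: 31.9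
- Friday's (time / s: target / %): 12.0: 5.1; 25.0: 13.6; 40.0: 21.0; 50.0: 20.6; 60.0: 21.3; 80.0: 22.6

(scatter of a reading: 1 percentage point)

- alpha: at 3.0 min add fresh partner, 50.0% of the amount charged, then wait 1.5 min
- delta: at 3.0 min take out 90% of the target then present, then wait 1.5 min
- beta: at 3.0 min add starting material, 50.0% of the amount charged, then wait 1.5 min
- zeta: change nothing and wait 1.5 min more

- what is taken out of target is counted as made
- at the start none of the gas is in solution
- additions bring no volume worth counting

* target, in percent of the starting material first charged, at 3.0 min
* the option that brings most further target ("none" if no option brings more than 2 percentage points) (alpha / delta / beta / zeta / none)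
* target present, with what was taken out counted in, in percent of the starting material first charged, after beta
* target present, with what was taken out counted in, in percent of the starting material first charged, after zeta

Sunday's target forms at 5.29 mM s⁻¹ between 15.0 s and 25.0 s, but at 0.357 mM s⁻¹ between 60.0 s and 120 s, a slowing by a factor of 14.8. Friday's run, with 2.06 times the starting material, falls from 8.50 mM s⁻¹ to 0.520 mM s⁻¹, a factor of 16.3. The late gains behind these factors, 3.4 percentage points on Sunday and 1.6 points on Friday, stand against a scatter of 1 point per reading, so the two factors are rough readings and are not held against each other. Both runs share the fresh partner charge and the held gas, and this reckoning, as a working assumption, charges the slowing to fresh partner, taken as the limiting reagent.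

Sunday's rate was 1.64 mM s⁻¹ between 40.0 s and 60.0 s, which with the last window gives a decay time of 26.3 s, shorter than 3.0 min. The remaining gain is then 0.39 points, so target stops near 32.3%.

That end gives the fresh-partner yield, c(target) at the end per c(fresh partner) charged: 26.9% in Sunday's flask, while Friday's last reading gives 38.9%. Alpha adds fresh partner, so this reckoning commits to alpha; beta adds none, so beta and zeta stay near 32.3%.

The forecast gives 32.4%, 39.7% after beta, 32.5% after zeta and names delta: “That points to an equilibrium rather than simple exhaustion”.

The flask gives 32.5%, with 32.8% after beta, 32.7% after zeta, and alpha as best. At 3.00 min it holds 53.2% of the starting material as open intermediate, with fresh partner at 0%. The yield applied to alpha's dose gives 16 points; the flask gains 15 points, against 9.2 points for delta and 0.29 points for beta.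

    starting material + coupling partner → open intermediate (k = 1.16 M⁻¹ s⁻¹)
    coupling partner + fresh partner → second intermediate (k = 0.773 M⁻¹ s⁻¹)
    open intermediate + second intermediate → target (k = 0.0648 M⁻¹ s⁻¹)
    2 second intermediate → homo product (k = 0.125 M⁻¹ s⁻¹)
    target ⇌ isomer of the product (K = 0.440, k = 0.135 s⁻¹)
    gas ⇌ coupling partner, rate k6*(csat - [coupling partner]) (kL = 8.15 s⁻¹)
    coupling partner → decomposed reagent (k = 0.0176 s⁻¹)

In a neighbouring flask with 1.6 M of starting material, the straight line through Sunday's and Friday's yields reaches 44.2%, which gives 20.9% target. The computed neighbouring flask holds 21.2%.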